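The labdane is cut at C11–C12 and the drimane core is traced back to (R)-carvone: ring B (C5–C10) with the C8 methyl and C9 oxygen is the carvone ring, and the C4 gem-dimethyl carbon is its isopropenyl carbon attached to the C5 stereocentre. The key step exploits exactly this: acid turns the isopropenyl group into the tertiary C4 cation, which a (Z)-vinylsilane tethered at C10 intercepts, forging C3–C4 and closing ring A as a trans-decalin with a C2=C3 alkene. Its substrate is carvone carrying, at C6 (future C10), a methyl cis and a (Z)-3-(trimethylsilyl)allyl chain trans to the isopropenyl group.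

Key step: step 5

Assumption: atoms C1–C11 are numbered as in drimane/labdane (C11 is the carbon on C9; α is the face opposite the C10 methyl), and chloride 22 is bought as the pure (E)-isomer.

Step 1
Reactants: 1 3-(trimethylsilyl)prop-2-yn-1-ol
Product: 2 (Z)-3-(trimethylsilyl)prop-2-en-1-ol
Conditions: H2 (1 atm), Ni(OAc)2·4H2O, NaBH4, ethylenediamine, EtOH, rt
Reagents that add atoms: none
Why: Catalytic semi-hydrogenation on P-2 nickel boride adds hydrogen syn to the silylalkyne and stops at the alkene, which fixes the Z geometry of the vinylsilane.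

Step 2
Reactants: 2 (Z)-3-(trimethylsilyl)prop-2-en-1-ol
Product: 3 (Z)-3-bromo-1-(trimethylsilyl)prop-1-ene
Conditions: CBr4, PPh3, CH2Cl2, 0 °C
Reagents that add atoms: carbon tetrabromide BrC(Br)(Br)Br
Why: Appel bromination converts the primary allylic alcohol into the bromide under neutral conditions that should leave the Z-vinylsilane untouched.

Step 3
Reactants: 4 (R)-(−)-carvone
Product: 6 (5R)-2,6-dimethyl-5-(prop-1-en-2-yl)cyclohex-2-en-1-one (6-methylcarvone as a mixture of C6 epimers), via lithium dienolate 5 (not isolated)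
Conditions: LDA, THF, −78 °C; MeI, −78 → 0 °C
Reagents that add atoms: iodomethane CI
Why: Kinetic deprotonation at the α′ carbon (C6) gives the cross-conjugated enolate, and its SN2 methylation (enolate alkylation) gives 6-methylcarvone, whose C6 configuration is irrelevant because the next enolate erases it.

Step 4
Reactants: 6 6-methylcarvone; 3 (Z)-3-bromo-1-(trimethylsilyl)prop-1-ene
Product: 8 (5S,6S)-2,6-dimethyl-5-(prop-1-en-2-yl)-6-[(2Z)-3-(trimethylsilyl)prop-2-en-1-yl]cyclohex-2-en-1-one, via lithium dienolate 7 (not isolated)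
Conditions: LDA, THF, −78 → 0 °C; 3, DMPU, −78 °C → rt
Reagents that add atoms: none
Why: Enolate alkylation of the fully substituted α′ enolate with the allylic bromide should occur anti to the neighbouring C5 isopropenyl group, which shields one face, so the quaternary centre (future C10) is set with the silylallyl chain trans and the methyl cis to isopropenyl.

Step 5
Reactants: 8 (5S,6S)-6-methyl-6-[(Z)-3-(trimethylsilyl)allyl]carvone
Product: 11 (4aS,8aS)-2,5,5,8a-tetramethyl-4a,5,8,8a-tetrahydronaphthalen-1(4H)-one (trans-fused 11-nordrima-2,7-dien-9-one), via tertiary C4 cation 9 (not isolated), via β-silyl cation 10 (not isolated)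
Conditions: CF3CO2H, CH2Cl2, 0 °C → rt; aq. NaHCO3 work-up
Reagents that add atoms: none
Why: Trifluoroacetic acid protonates the 1,1-disubstituted isopropenyl alkene, the most basic π bond (the enone is deactivated and the vinylsilane is less nucleophilic), to give tertiary cation 9 in which C4 already carries both methyl groups. The Z-vinylsilane then attacks through its silicon-bearing carbon, forming C3–C4 and the β-silyl-stabilised cation 10, and loss of the silyl group to trifluoroacetate leaves the C2=C3 alkene; the closest known reaction type is the vinylsilane-terminated cation–olefin cyclisation. Ring A closes in a 6-endo mode with respect to the vinylsilane π bond through a chair-like transition state. No new stereocentre is created: C5 and C10 are already in place, and because the cation arm on C5 and the silylallyl arm on C10 are trans on the carvone ring, only the trans ring fusion can form. The step needs ipso capture to outrun protodesilylation, proton loss from the cation toward C5 (which would endanger the C5 configuration) and hydride shift; the Z geometry lines the C–Si bond up with the developing empty orbital and makes the six-membered closure fast, and the reaction is run cold in a weakly nucleophilic medium.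

Step 6
Reactants: 11 11-nordrima-2,7-dien-9-one
Product: 12 (4aS,8aS)-2,5,5,8a-tetramethyloctahydronaphthalen-1(2H)-one (11-nordriman-9-one, C8 epimers)
Conditions: H2 (1 atm), 10% Pd/C, EtOAc, rt
Reagents that add atoms: none
Why: Catalytic hydrogenation should saturate both the isolated C2=C3 alkene and the enone C7=C8 bond without touching the hindered C9 ketone, and the C8 epimer ratio does not matter because C8 becomes sp2 in the next step.

Step 7
Reactants: 12 11-nordriman-9-one
Product: 14 (4aS,8aS)-2,5,5,8a-tetramethyl-3,4,4a,5,6,7,8,8a-octahydronaphthalen-1-yl trifluoromethanesulfonate (11-nordrim-8-en-9-yl triflate), via potassium enolate 13 (not isolated)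
Conditions: KHMDS, THF, −78 → 0 °C; PhNTf2, −78 °C → rt
Reagents that add atoms: N-phenylbis(trifluoromethanesulfonimide) O=S(=O)(N(c1ccccc1)S(=O)(=O)C(F)(F)F)C(F)(F)F
Why: C8 carries the only enolisable hydrogen, so deprotonation gives a single enolate whose O-sulfonylation (enol triflate formation) gives the tetrasubstituted C8=C9 triflate.

Step 8
Reactants: 14 11-nordrim-8-en-9-yl triflate
Product: 15 methyl (4aS,8aS)-2,5,5,8a-tetramethyl-3,4,4a,5,6,7,8,8a-octahydronaphthalene-1-carboxylate (methyl drim-8-en-11-oate)
Conditions: CO (1 atm), Pd(OAc)2 (cat.), dppp (cat.), Et3N, MeOH–DMF, 70 °C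
Reagents that add atoms: carbon monoxide [C-]#[O+]; methanol CO
Why: Palladium-catalysed methoxycarbonylation of the enol triflate (oxidative addition, CO insertion, methanolysis) installs C11 on C9 as the methyl ester.

Step 9
Reactants: 15 methyl drim-8-en-11-oate
Product: 16 methyl 8α,9α-epoxydriman-11-oate
Conditions: mCPBA, NaHCO3, CH2Cl2, 0 °C → rt
Reagents that add atoms: 3-chloroperoxybenzoic acid O=C(OO)c1cccc(Cl)c1
Why: Prilezhaev epoxidation of the tetrasubstituted alkene, whose ester is twisted out of conjugation, should occur on the α face because the axial C10 methyl blocks the β face, which sets the C8–O bond α.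

Step 10
Reactants: 16 methyl 8α,9α-epoxydriman-11-oate
Product: 18 methyl (1R,2R,4aS,8aS)-2-hydroxy-2,5,5,8a-tetramethyldecahydronaphthalene-1-carboxylate (methyl 8α-hydroxydriman-11-oate), via samarium enolate 17 (not isolated)
Conditions: SmI2 (2.5 equiv), HMPA, Me2NCH2CH2OH, THF, 0 °C
Reagents that add atoms: none
Why: Samarium diiodide reductive cleavage of the α,β-epoxy ester breaks only the C9–O bond, so the 8α oxygen stays, and the enolate should be protonated at C9 from the α face (the β face carries the axial C8 and C10 methyls) to give the equatorial 9β ester.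

Step 11
Reactants: 18 methyl 8α-hydroxydriman-11-oate
Product: 19 driman-8α,11-diol (8α-OH, 9β-CH2OH)
Conditions: LiAlH4, THF, 0 °C; Rochelle salt work-up
Reagents that add atoms: none
Why: Hydride reduction of the ester gives the primary C11 alcohol, and at low temperature the tertiary alkoxide should neither fragment by retro-aldol nor allow C9 to epimerise.

Step 12
Reactants: 19 driman-8α,11-diol
Product: 20 11-iododriman-8α-ol
Conditions: I2, PPh3, imidazole, CH2Cl2, 0 °C → rt
Reagents that add atoms: iodine II
Why: Appel-type iodination activates only the primary C11 hydroxyl, since the tertiary C8 hydroxyl is too hindered to form the alkoxyphosphonium ion and four-membered ether formation is slow.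

Step 13
Reactants: 20 11-iododriman-8α-ol
Product: 21 11-iodo-8α-(trimethylsilyloxy)drimane
Conditions: TMSOTf, 2,6-lutidine, CH2Cl2, −78 → 0 °C
Reagents that add atoms: trimethylsilyl trifluoromethanesulfonate C[Si](C)(C)OS(=O)(=O)C(F)(F)F
Why: Silyl ether formation with the highly electrophilic silyl triflate caps the hindered tertiary alcohol so that no acidic proton remains for the organomagnesium step.

Step 14
Reactants: 21 11-iodo-8α-(trimethylsilyloxy)drimane; 22 (E)-4-chloro-3-methylbut-2-en-1-yl acetate
Product: 25 (13E)-8α-hydroxylabd-13-en-15-yl acetate (target), via Grignard reagent 23 (not isolated), via trimethylsilyl ether 24 (not isolated)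
Conditions: Mg, THF, 40 °C; then added to 22, Li2CuCl4 (5 mol %), THF, −78 → 0 °C; then 0.5 M HCl, THF, 0 °C
Reagents that add atoms: none
Why: Magnesium insertion gives the primary Grignard reagent, copper-catalysed Grignard allylic substitution at low temperature should displace the primary allylic chloride at its own carbon with retention of the E alkene and faster than the acetate is attacked, and the dilute-acid work-up removes the labile trimethylsilyl ether.

Compound list
1 | 3-(trimethylsilyl)prop-2-yn-1-ol | C[Si](C)(C)C#CCO | starting material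
2 | (Z)-3-(trimethylsilyl)prop-2-en-1-ol | C[Si](C)(C)/C=C\CO | intermediate
3 | (Z)-3-bromo-1-(trimethylsilyl)prop-1-ene | C[Si](C)(C)/C=C\CBr | intermediate
4 | (R)-(−)-carvone, (5R)-2-methyl-5-(prop-1-en-2-yl)cyclohex-2-en-1-one | CC1=CC[C@H](CC1=O)C(C)=C | starting material
5 | lithium dienolate of 4 (O–Li on C1, C1=C6 and C2=C3) | [Li]OC1=C[C@H](C(C)=C)CC=C1C | intermediate (not isolated)
6 | (5R)-2,6-dimethyl-5-(prop-1-en-2-yl)cyclohex-2-en-1-one, 6-methylcarvone, C6 epimers | O=C1C(C)[C@H](C(C)=C)CC=C1C | intermediate
7 | lithium dienolate of 6 (O–Li on C1, C1=C6 and C2=C3) | [Li]OC1=C(C)[C@H](C(C)=C)CC=C1C | intermediate (not isolated)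
8 | (5S,6S)-2,6-dimethyl-5-(prop-1-en-2-yl)-6-[(2Z)-3-(trimethylsilyl)prop-2-en-1-yl]cyclohex-2-en-1-one | O=C1[C@@](C)(C/C=C\[Si](C)(C)C)[C@H](C(C)=C)CC=C1C | intermediate
9 | tertiary carbocation from protonation of the isopropenyl group of 8 (cation at future C4) | O=C1[C@@](C)(C/C=C\[Si](C)(C)C)[C@H]([C+](C)C)CC=C1C | intermediate (not isolated)
10 | β-silyl cation after C3–C4 bond formation (cation at C2, SiMe3 on C3, C3 configuration transient and not specified) | O=C1[C@@]2(C)C[CH+]C([Si](C)(C)C)C(C)(C)[C@@H]2CC=C1C | intermediate (not isolated)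
11 | (4aS,8aS)-2,5,5,8a-tetramethyl-4a,5,8,8a-tetrahydronaphthalen-1(4H)-one, trans-fused 11-nordrima-2,7-dien-9-one | O=C1[C@@]2(C)CC=CC(C)(C)[C@@H]2CC=C1C | intermediate
12 | (4aS,8aS)-2,5,5,8a-tetramethyloctahydronaphthalen-1(2H)-one, 11-nordriman-9-one, C8 epimers | O=C1[C@@]2(C)CCCC(C)(C)[C@@H]2CCC1C | intermediate
13 | potassium enolate of 12 (C8=C9) | CC1=C(O[K])[C@@]2(C)CCCC(C)(C)[C@@H]2CC1 | intermediate (not isolated)
14 | (4aS,8aS)-2,5,5,8a-tetramethyl-3,4,4a,5,6,7,8,8a-octahydronaphthalen-1-yl trifluoromethanesulfonate | CC1=C(OS(=O)(=O)C(F)(F)F)[C@@]2(C)CCCC(C)(C)[C@@H]2CC1 | intermediate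
15 | methyl drim-8-en-11-oate | CC1=C(C(=O)OC)[C@@]2(C)CCCC(C)(C)[C@@H]2CC1 | intermediate
16 | methyl 8α,9α-epoxydriman-11-oate | COC(=O)[C@@]31[C@@]2(C)CCCC(C)(C)[C@@H]2CC[C@@]1(C)O3 | intermediate
17 | samarium(III) ester enolate with 8α-O–SmI2 alkoxide (enolate geometry not specified) | COC(O[Sm](I)I)=C1[C@@]2(C)CCCC(C)(C)[C@@H]2CC[C@@]1(C)O[Sm](I)I | intermediate (not isolated)
18 | methyl (1R,2R,4aS,8aS)-2-hydroxy-2,5,5,8a-tetramethyldecahydronaphthalene-1-carboxylate, methyl 8α-hydroxydriman-11-oate | COC(=O)[C@@H]1[C@@]2(C)CCCC(C)(C)[C@@H]2CC[C@@]1(C)O | intermediate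
19 | driman-8α,11-diol | OC[C@@H]1[C@@]2(C)CCCC(C)(C)[C@@H]2CC[C@@]1(C)O | intermediate
20 | 11-iododriman-8α-ol | IC[C@@H]1[C@@]2(C)CCCC(C)(C)[C@@H]2CC[C@@]1(C)O | intermediate
21 | 11-iodo-8α-(trimethylsilyloxy)drimane | IC[C@@H]1[C@@]2(C)CCCC(C)(C)[C@@H]2CC[C@@]1(C)O[Si](C)(C)C | intermediate
22 | (E)-4-chloro-3-methylbut-2-en-1-yl acetate | CC(=O)OC/C=C(\C)CCl | starting material
23 | [8α-(trimethylsilyloxy)driman-11-yl]magnesium iodide | I[Mg]C[C@@H]1[C@@]2(C)CCCC(C)(C)[C@@H]2CC[C@@]1(C)O[Si](C)(C)C | intermediate (not isolated)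
24 | (13E)-8α-(trimethylsilyloxy)labd-13-en-15-yl acetate | CC(=O)OC/C=C(\C)CC[C@@H]1[C@@]2(C)CCCC(C)(C)[C@@H]2CC[C@@]1(C)O[Si](C)(C)C | intermediate (not isolated)
25 | (13E)-8α-hydroxylabd-13-en-15-yl acetate, [(2E)-5-[(1R,2R,4aS,8aS)-2-hydroxy-2,5,5,8a-tetramethyldecahydronaphthalen-1-yl]-3-methylpent-2-en-1-yl] acetate | CC(=O)OC/C=C(\C)CC[C@@H]1[C@@]2(C)CCCC(C)(C)[C@@H]2CC[C@@]1(C)O | target

Total step count: 14. Longest linear sequence: 13 steps (steps 1, 2 and 4–14, counted from 3-(trimethylsilyl)prop-2-yn-1-ol; the branch from (R)-carvone, steps 3–14, is 12 steps long and joins at step 4).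

Steps most likely to fail

Step 5. The vinylsilane may be cleaved by the acid, or the C4 cation may lose a proton or shift a hydride before it is captured, which would return open-chain alkenes and could erode C5. The fallback generates the cation without a free strong acid. It sets out from 8: a Mukaiyama hydration of the isopropenyl group (Co(acac)2 cat., PhSiH3, O2, i-PrOH, rt; hydrogen-atom transfer should pick the 1,1-disubstituted alkene) would give the tertiary alcohol (5R,6S)-5-(2-hydroxypropan-2-yl)-2,6-dimethyl-6-[(Z)-3-(trimethylsilyl)prop-2-enyl]cyclohex-2-en-1-one F1. Ionisation of this alcohol with SnCl4 in CH2Cl2 at −78 °C should then produce the same C4 cation under aprotic conditions, and the same vinylsilane capture brings the sequence back to the route at 11.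

Step 14. The Grignard reagent may attack the γ carbon of the allylic chloride or the acetate carbonyl, or magnesium insertion at the hindered C11 iodide may be incomplete and accompanied by dimerisation. The fallback reverses the electronic demand with a sulfone-stabilised carbanion at C11. It sets out from 21: displacement of iodide with PhSNa (DMF, 60 °C) should give 11-(phenylsulfanyl)-8α-(trimethylsilyloxy)drimane F2, and oxidation (mCPBA, NaHCO3, CH2Cl2, 0 °C) gives 11-(phenylsulfonyl)-8α-(trimethylsilyloxy)drimane F3. Deprotonation (n-BuLi, THF, −78 °C) and alkylation with chloride 22, which stabilised carbanions attack at the CH2Cl carbon, should give (13E)-11-(phenylsulfonyl)-8α-(trimethylsilyloxy)labd-13-en-15-yl acetate F4 as C11 epimers. Reductive desulfonylation (6% Na/Hg, Na2HPO4, MeOH–THF, −20 °C) comes back to the route at silyl ether 24, which the acidic work-up of step 14 converts into 25.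

Step 10. The samarium enolate may eliminate its β-alkoxide back to ester 15, the aldolate may fragment by retro-aldol, or C9 may be protonated on the wrong face. The fallback sets C9 by hydroboration of an exocyclic alkene instead of by enolate protonation. It sets out from 15: DIBAL-H (CH2Cl2, −78 °C) should give drim-8-en-11-ol F5, and mCPBA epoxidation on the α face gives 8α,9α-epoxydriman-11-ol F6. PPh3/I2/imidazole gives 11-iodo-8α,9α-epoxydrimane F7, and zinc dust in ethanol should open it reductively to drim-9(11)-en-8α-ol F8 with the C8–O bond untouched. Hydroboration–oxidation (BH3·THF; NaOH, H2O2) should add hydrogen to C9 from the α face and comes back to the route at diol 19.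

Further compounds
F1 | step 5 | (5R,6S)-5-(2-hydroxypropan-2-yl)-2,6-dimethyl-6-[(Z)-3-(trimethylsilyl)prop-2-enyl]cyclohex-2-en-1-one | O=C1[C@@](C)(C/C=C\[Si](C)(C)C)[C@H](C(C)(C)O)CC=C1C
F2 | step 14 | 11-(phenylsulfanyl)-8α-(trimethylsilyloxy)drimane | c3ccccc3SC[C@@H]1[C@@]2(C)CCCC(C)(C)[C@@H]2CC[C@@]1(C)O[Si](C)(C)C
F3 | step 14 | 11-(phenylsulfonyl)-8α-(trimethylsilyloxy)drimane | O=S(=O)(c3ccccc3)C[C@@H]1[C@@]2(C)CCCC(C)(C)[C@@H]2CC[C@@]1(C)O[Si](C)(C)C
F4 | step 14 | (13E)-11-(phenylsulfonyl)-8α-(trimethylsilyloxy)labd-13-en-15-yl acetate, C11 epimers | CC(=O)OC/C=C(\C)CC([C@@H]1[C@@]2(C)CCCC(C)(C)[C@@H]2CC[C@@]1(C)O[Si](C)(C)C)S(=O)(=O)c3ccccc3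
F5 | step 10 | drim-8-en-11-ol | CC1=C(CO)[C@@]2(C)CCCC(C)(C)[C@@H]2CC1
F6 | step 10 | 8α,9α-epoxydriman-11-ol | OC[C@@]31[C@@]2(C)CCCC(C)(C)[C@@H]2CC[C@@]1(C)O3
F7 | step 10 | 11-iodo-8α,9α-epoxydrimane | IC[C@@]31[C@@]2(C)CCCC(C)(C)[C@@H]2CC[C@@]1(C)O3
F8 | step 10 | drim-9(11)-en-8α-ol | C=C1[C@@]2(C)CCCC(C)(C)[C@@H]2CC[C@@]1(C)O
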